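The cyclohexane is cut across two para-related ring bonds: C(OH)(CH3)–C(quaternary) and C(ylidene)–CH. The feature exploited is that the carbinol carbon with its oxygen and the ylidene carbon (the β-carbon of the enal) stand 1,4 across the ring, so the ring is a masked 7-oxabicyclo[2.2.1]heptane. An intramolecular Diels–Alder reaction of a 2,5-disubstituted furan with a tethered α-substituted enal should form both bonds, both quaternary carbons and the ring CH stereocentre in one operation. The precursor is a furfuryl allyl sulfide: its CH2–S–CH2 tether later becomes the two vicinal C-methyl groups, and β-elimination of the oxygen bridge releases the tertiary alcohol and the tetrasubstituted enal.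

Key step: step 11

Remark 1: the CH(CH3) carbon of the furan side chain is formed without control in step 2 and is carried as both epimers (written 2RS, left open in the SMILES) from 3 to 29; it becomes sp2 in step 19.
Remark 2: 1, 9, 10 and 22 are taken as commercial.
Remark 3: the catalyst enantiomer in step 11 is assigned by analogy with the reported sense for 2-methylacrolein; this sense is recalled, not derived here, and the enantiomeric catalyst is equally available.

Step 1
Reactants: 1 2-acetylfuran
Product: 2 2-(prop-1-en-2-yl)furan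
Conditions: Ph3PCH3Br, KOtBu, THF, 0 °C → rt
Reagents that add atoms: methyltriphenylphosphonium bromide, C[P+](c1ccccc1)(c1ccccc1)c1ccccc1.[Br-]
Why: Wittig methylenation of the methyl ketone with the non-stabilised ylide should give the 1,1-disubstituted alkene.

Step 2
Reactants: 2 2-(prop-1-en-2-yl)furan
Product: 4 (2RS)-2-(furan-2-yl)propan-1-ol, via the B-alkyl-9-BBN adduct 3 (not isolated)
Conditions: 9-BBN, THF, 0 °C → rt; then NaOH, H2O2, 0 °C
Reagents that add atoms: hydrogen peroxide, OO
Why: Anti-Markovnikov hydroboration–oxidation places oxygen on the terminal carbon; the new methine centre is not controlled and is removed in step 19.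

Step 3
Reactants: 4 (2RS)-2-(furan-2-yl)propan-1-ol
Product: 5 triethyl{[(2RS)-2-(furan-2-yl)propyl]oxy}silane
Conditions: Et3SiCl, imidazole, CH2Cl2, 0 °C
Reagents that add atoms: chlorotriethylsilane, CC[Si](Cl)(CC)CC
Why: Silylation of the primary alcohol installs the triethylsilyl ether that is later converted directly into the aldehyde.

Step 4
Reactants: 5 triethyl{[(2RS)-2-(furan-2-yl)propyl]oxy}silane
Product: 7 (5-{(2RS)-1-[(triethylsilyl)oxy]propan-2-yl}furan-2-yl)methanol, via the 5-lithiofuran 6 (not isolated)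
Conditions: n-BuLi, THF, −78 → 0 °C; (CH2O)n, 0 °C → rt; aq. NH4Cl
Reagents that add atoms: paraformaldehyde (as formaldehyde), C=O
Why: α-Lithiation of the 2-alkylfuran at its free C-5 followed by hydroxymethylation is the standard route to 5-substituted furfuryl alcohols.

Step 5
Reactants: 7 (5-{(2RS)-1-[(triethylsilyl)oxy]propan-2-yl}furan-2-yl)methanol
Product: 8 S-[(5-{(2RS)-1-[(triethylsilyl)oxy]propan-2-yl}furan-2-yl)methyl] ethanethioate
Conditions: PPh3, DIAD, AcSH, THF, 0 °C
Reagents that add atoms: thioacetic acid, CC(=O)S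
Why: Mitsunobu reaction of the primary furfuryl alcohol with thioacetic acid introduces sulfur without passing through an unstable furfuryl halide.

Step 6
Reactants: 9 methyl acrylate; 10 4-[(tert-butyldimethylsilyl)oxy]butanal
Product: 11 methyl (3RS)-6-[(tert-butyldimethylsilyl)oxy]-3-hydroxy-2-methylidenehexanoate
Conditions: DABCO, 1,4-dioxane/H2O, rt
Reagents that add atoms: none
Why: Morita–Baylis–Hillman reaction joins the acrylate α-carbon to the aldehyde; the carbinol centre is racemic and disappears in step 8.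

Step 7
Reactants: 11 methyl (3RS)-6-[(tert-butyldimethylsilyl)oxy]-3-hydroxy-2-methylidenehexanoate
Product: 12 methyl (3RS)-3-acetoxy-6-[(tert-butyldimethylsilyl)oxy]-2-methylidenehexanoate
Conditions: Ac2O, Et3N, DMAP (cat.), CH2Cl2, 0 °C
Reagents that add atoms: acetic anhydride, CC(=O)OC(C)=O
Why: Acetylation turns the allylic hydroxyl into the leaving group for the allylic transposition.

Step 8
Reactants: 8 S-furfuryl thioacetate; 12 allylic acetate
Product: 14 methyl (2Z)-6-[(tert-butyldimethylsilyl)oxy]-2-({[(5-{(2RS)-1-[(triethylsilyl)oxy]propan-2-yl}furan-2-yl)methyl]sulfanyl}methyl)hex-2-enoate, via the furfuryl thiol 13 (not isolated)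
Conditions: K2CO3, MeOH (degassed), 0 °C; then 12, 0 °C → rt
Reagents that add atoms: none
Why: Methanolysis frees the thiolate, which displaces the acetate in an SN2′ addition–elimination; this should give the more stable trisubstituted alkene with the alkyl chain trans to the ester and cis to CH2S.

Step 9
Reactants: 14 sulfide enoate
Product: 15 (2Z)-6-[(tert-butyldimethylsilyl)oxy]-2-({[(5-{(2RS)-1-[(triethylsilyl)oxy]propan-2-yl}furan-2-yl)methyl]sulfanyl}methyl)hex-2-en-1-ol
Conditions: i-Bu2AlH (2.2 equiv), CH2Cl2, −78 °C; Rochelle salt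
Reagents that add atoms: none
Why: 1,2-Reduction of the enoate with i-Bu2AlH should give the allylic alcohol without touching the alkene geometry, the sulfide or the silyl ethers.

Step 10
Reactants: 15 allylic alcohol
Product: 16 (2Z)-6-[(tert-butyldimethylsilyl)oxy]-2-({[(5-{(2RS)-1-[(triethylsilyl)oxy]propan-2-yl}furan-2-yl)methyl]sulfanyl}methyl)hex-2-enal
Conditions: MnO2, CH2Cl2, rt
Reagents that add atoms: none
Why: MnO2 oxidises the allylic alcohol chemoselectively to the enal and leaves the dialkyl sulfide and the furan alone.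

Step 11
Reactants: 16 furan-tethered enal
Product: 17 (3aS,6R,7S,7aR)-7-{3-[(tert-butyldimethylsilyl)oxy]propyl}-6-{(2RS)-1-[(triethylsilyl)oxy]propan-2-yl}-1,6,7,7a-tetrahydro-3H-3a,6-epoxy-2-benzothiophene-7a-carbaldehyde (7-oxanorbornene with exo-fused thiolane, endo CHO, exo silyloxypropyl chain)
Conditions: (S)-o-tolyl-CBS-oxazaborolidine (20 mol %), HNTf2 (18 mol %), CH2Cl2, −78 → −40 °C; Et3N quench
Reagents that add atoms: none
Why: The triflimide-activated oxazaborolidine binds the formyl group of the s-trans enal, and the furan adds across C-α/C-β in a concerted, asynchronous normal-demand [4+2] cycloaddition that forms furan C-2–C-α and furan C-5–C-β together; the closest known reaction types are the intramolecular Diels–Alder reaction of furans through a three-atom heteroatom tether and oxazaborolidinium-catalysed enantioselective Diels–Alder reactions of 2-substituted enals, including those with furans. The cyclohexene ring of the 7-oxanorbornene closes by this cycloaddition, and the thiolane closes with it as a five-membered ring fused across the new bridgehead–quaternary bond, which only the exo-tether transition state allows. Addition is suprafacial on the (Z)-alkene, so the tether carbon (future CH3) and the silyloxypropyl chain stay cis; the exo tether places both syn to the oxygen bridge and the formyl group endo, which fixes the quaternary carbon, the ring CH and both bridgeheads relative to one another. The absolute sense should come from the catalyst: in the accepted assembly (formyl C–H···O contact, one enal face covered by an aryl group) the (S)-enantiomer, by analogy with 2-methylacrolein, should leave open the C-α face from which CHO, C=C and CH2S appear clockwise, the face required here. The step needs periselectivity over Friedel–Crafts-type conjugate addition and must not revert; both furan α-positions are blocked, the reaction is intramolecular and run cold, and the adduct is taken directly into step 12.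

Step 12
Reactants: 17 cycloadduct aldehyde
Product: 18 ethyl (2E)-3-[(3aS,6R,7S,7aR)-7-{3-[(tert-butyldimethylsilyl)oxy]propyl}-6-{(2RS)-1-[(triethylsilyl)oxy]propan-2-yl}-1,6,7,7a-tetrahydro-3H-3a,6-epoxy-2-benzothiophen-7a-yl]prop-2-enoate
Conditions: (EtO)2P(O)CH2CO2Et, NaH, THF, 0 °C → rt
Reagents that add atoms: triethyl phosphonoacetate, CCOC(=O)CP(=O)(OCC)OCC
Why: Horner–Wadsworth–Emmons olefination of the non-enolisable neopentyl aldehyde adds the two carbons that complete the three-carbon arm on the quaternary carbon.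

Step 13
Reactants: 18 unsaturated ester
Product: 19 ethyl 3-[(1S,2S,3S,4R)-3-{3-[(tert-butyldimethylsilyl)oxy]propyl}-1,2-dimethyl-4-{(2RS)-1-[(triethylsilyl)oxy]propan-2-yl}-7-oxabicyclo[2.2.1]heptan-2-yl]propanoate
Conditions: Raney Ni (W-2), H2 (1 atm), EtOH, rt
Reagents that add atoms: none
Why: Raney nickel hydrogenolysis of both C–S bonds turns the thiolane into the two vicinal methyl groups while the strained ring alkene and the enoate C=C are hydrogenated; no stereocentre is touched.

Step 14
Reactants: 19 saturated ester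
Product: 20 3-[(1S,2S,3S,4R)-3-{3-[(tert-butyldimethylsilyl)oxy]propyl}-1,2-dimethyl-4-{(2RS)-1-[(triethylsilyl)oxy]propan-2-yl}-7-oxabicyclo[2.2.1]heptan-2-yl]propanal
Conditions: i-Bu2AlH (1.1 equiv), CH2Cl2, −78 °C
Reagents that add atoms: none
Why: Partial reduction of the only ester at −78 °C stops at the aldehyde because the tetrahedral aluminium alkoxide survives until work-up.

Step 15
Reactants: 20 aldehyde
Product: 21 (2E)-2-methyl-5-[(1S,2S,3S,4R)-3-{3-[(tert-butyldimethylsilyl)oxy]propyl}-1,2-dimethyl-4-{(2RS)-1-[(triethylsilyl)oxy]propan-2-yl}-7-oxabicyclo[2.2.1]heptan-2-yl]pent-2-enal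
Conditions: Ph3P=C(CH3)CHO, toluene, 90 °C
Reagents that add atoms: 2-(triphenylphosphoranylidene)propanal, CC(C=O)=P(c1ccccc1)(c1ccccc1)c1ccccc1
Why: Wittig reaction with the stabilised formyl ylide should give the (E)-trisubstituted enal under thermodynamic control of the oxaphosphetane.

Step 16
Reactants: 22 (S)-citronellal
Product: 24 (3S)-3,7-dimethyloct-6-en-1-yne, via the enol nonaflate 23 (not isolated)
Conditions: n-C4F9SO2F, phosphazene base P2-Et, DMF, −20 °C → rt
Reagents that add atoms: none
Why: One-pot enol nonaflation and base-induced elimination converts the CH2–CHO unit into a terminal alkyne without adding carbon; the stereocentre is β to the carbonyl and is not touched.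

Step 17
Reactants: 21 enal; 24 alkyne
Product: 27 (3E,5R,6E,8S)-1-[(1S,2S,3S,4R)-3-{3-[(tert-butyldimethylsilyl)oxy]propyl}-1,2-dimethyl-4-{(2RS)-1-[(triethylsilyl)oxy]propan-2-yl}-7-oxabicyclo[2.2.1]heptan-2-yl]-4,8,12-trimethyltrideca-3,6,11-trien-5-ol, via the alkenyldicyclohexylborane 25 (not isolated), via the alkenyl(ethyl)zinc 26 (not isolated)
Conditions: 24, Cy2BH, toluene, 0 °C → rt; Et2Zn, −78 °C; (+)-MIB [(2R)-3-exo-morpholinoisoborneol] (10 mol %); 21, −20 → 0 °C; aq. NH4Cl
Reagents that add atoms: none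
Why: Syn hydroboration gives the (E)-alkenylborane, boron-to-zinc exchange gives the alkenylzinc, and amino-alcohol-catalysed addition should deliver it to the Re face of the aldehyde to set the (5R) carbinol, since the (−)-ligand is known to direct organozinc reagents to the Si face.

Step 18
Reactants: 27 bis-allylic alcohol
Product: 28 (3E,5R,6E,8S)-1-[(1S,2S,3S,4R)-3-{3-[(tert-butyldimethylsilyl)oxy]propyl}-1,2-dimethyl-4-{(2RS)-1-[(triethylsilyl)oxy]propan-2-yl}-7-oxabicyclo[2.2.1]heptan-2-yl]-4,8,12-trimethyltrideca-3,6,11-trien-5-yl acetate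
Conditions: Ac2O, pyridine, DMAP (cat.), CH2Cl2, 0 °C
Reagents that add atoms: acetic anhydride, CC(=O)OC(C)=O
Why: Acetylation meets only the secondary alcohol, because the tertiary hydroxyl is still masked as the oxygen bridge and both primary hydroxyls are silylated.

Step 19
Reactants: 28 acetate
Product: 30 (2Z)-2-[(2R,3S,4S)-3-[(3E,5R,6E,8S)-5-acetoxy-4,8,12-trimethyltrideca-3,6,11-trien-1-yl]-2-{3-[(tert-butyldimethylsilyl)oxy]propyl}-4-hydroxy-3,4-dimethylcyclohexylidene]propanal, via the oxa-bridged aldehyde 29 (not isolated)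
Conditions: (COCl)2, DMSO, CH2Cl2, −78 → −40 °C; Et3N, −78 → 0 °C; then DBU, rt
Reagents that add atoms: none
Why: Swern conditions are known to convert primary triethylsilyl ethers directly into aldehydes while tert-butyldimethylsilyl ethers survive, and DBU then triggers E1cB β-elimination of the bridging alkoxide, which unveils the tertiary alcohol and the tetrasubstituted enal; because this oxa-Michael opening is reversible, the alkene should settle in the (Z) geometry with the small formyl group syn to the substituted ring CH.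

Step 20
Reactants: 30 silyl ether
Product: 31 (2Z)-2-[(2R,3S,4S)-3-[(3E,5R,6E,8S)-5-acetoxy-4,8,12-trimethyltrideca-3,6,11-trien-1-yl]-4-hydroxy-2-(3-hydroxypropyl)-3,4-dimethylcyclohexylidene]propanal (CNP0259235.1)
Conditions: HF·pyridine, pyridine, THF, 0 °C → rt
Reagents that add atoms: none
Why: Buffered fluoride cleaves the primary silyl ether under conditions that should leave the bis-allylic acetate, the enal and the tertiary alcohol untouched.

Compound list
1 | 2-acetylfuran | CC(=O)c1ccco1 | starting material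
2 | 2-(prop-1-en-2-yl)furan | CC(=C)c1ccco1 | intermediate
3 | 9-[2-(furan-2-yl)propyl]-9-borabicyclo[3.3.1]nonane (not isolated) | CC(CB1C2CCCC1CCC2)c1ccco1 | intermediate
4 | (2RS)-2-(furan-2-yl)propan-1-ol | CC(CO)c1ccco1 | intermediate
5 | triethyl{[(2RS)-2-(furan-2-yl)propyl]oxy}silane | CC(CO[Si](CC)(CC)CC)c1ccco1 | intermediate
6 | (5-{(2RS)-1-[(triethylsilyl)oxy]propan-2-yl}furan-2-yl)lithium (not isolated) | CC(CO[Si](CC)(CC)CC)c1ccc([Li])o1 | intermediate
7 | (5-{(2RS)-1-[(triethylsilyl)oxy]propan-2-yl}furan-2-yl)methanol | CC(CO[Si](CC)(CC)CC)c1ccc(CO)o1 | intermediate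
8 | S-[(5-{(2RS)-1-[(triethylsilyl)oxy]propan-2-yl}furan-2-yl)methyl] ethanethioate | CC(CO[Si](CC)(CC)CC)c1ccc(CSC(C)=O)o1 | intermediate
9 | methyl acrylate | C=CC(=O)OC | starting material
10 | 4-[(tert-butyldimethylsilyl)oxy]butanal | CC(C)(C)[Si](C)(C)OCCCC=O | starting material
11 | methyl (3RS)-6-[(tert-butyldimethylsilyl)oxy]-3-hydroxy-2-methylidenehexanoate | C=C(C(=O)OC)C(O)CCCO[Si](C)(C)C(C)(C)C | intermediate
12 | methyl (3RS)-3-acetoxy-6-[(tert-butyldimethylsilyl)oxy]-2-methylidenehexanoate | C=C(C(=O)OC)C(OC(C)=O)CCCO[Si](C)(C)C(C)(C)C | intermediate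
13 | (5-{(2RS)-1-[(triethylsilyl)oxy]propan-2-yl}furan-2-yl)methanethiol (not isolated) | CC(CO[Si](CC)(CC)CC)c1ccc(CS)o1 | intermediate
14 | methyl (2Z)-6-[(tert-butyldimethylsilyl)oxy]-2-({[(5-{(2RS)-1-[(triethylsilyl)oxy]propan-2-yl}furan-2-yl)methyl]sulfanyl}methyl)hex-2-enoate | COC(=O)/C(CSCc1ccc(C(C)CO[Si](CC)(CC)CC)o1)=C/CCCO[Si](C)(C)C(C)(C)C | intermediate
15 | (2Z)-allylic alcohol from 14 (CH2OH in place of CO2CH3) | OC/C(CSCc1ccc(C(C)CO[Si](CC)(CC)CC)o1)=C/CCCO[Si](C)(C)C(C)(C)C | intermediate
16 | (2Z)-enal from 15 (CHO in place of CH2OH) | O=C/C(CSCc1ccc(C(C)CO[Si](CC)(CC)CC)o1)=C/CCCO[Si](C)(C)C(C)(C)C | intermediate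
17 | (3aS,6R,7S,7aR)-cycloadduct aldehyde (see step 11) | O=C[C@@]1(CS2)[C@H](CCCO[Si](C)(C)C(C)(C)C)[C@@]3(C(C)CO[Si](CC)(CC)CC)C=C[C@]1(C2)O3 | intermediate
18 | ethyl (2E)-3-[(3aS,6R,7S,7aR)-cycloadduct-7a-yl]prop-2-enoate (see step 12) | CCOC(=O)/C=C/[C@@]1(CS2)[C@H](CCCO[Si](C)(C)C(C)(C)C)[C@@]3(C(C)CO[Si](CC)(CC)CC)C=C[C@]1(C2)O3 | intermediate
19 | ethyl 3-[(1S,2S,3S,4R)-3-{3-[(tert-butyldimethylsilyl)oxy]propyl}-1,2-dimethyl-4-{(2RS)-1-[(triethylsilyl)oxy]propan-2-yl}-7-oxabicyclo[2.2.1]heptan-2-yl]propanoate | CCOC(=O)CC[C@@]1(C)[C@H](CCCO[Si](C)(C)C(C)(C)C)[C@@]2(C(C)CO[Si](CC)(CC)CC)CC[C@]1(C)O2 | intermediate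
20 | propanal corresponding to 19 (CHO in place of CO2Et) | O=CCC[C@@]1(C)[C@H](CCCO[Si](C)(C)C(C)(C)C)[C@@]2(C(C)CO[Si](CC)(CC)CC)CC[C@]1(C)O2 | intermediate
21 | (2E)-2-methylpent-2-enal from 20 (see step 15) | O=C/C(C)=C/CC[C@@]1(C)[C@H](CCCO[Si](C)(C)C(C)(C)C)[C@@]2(C(C)CO[Si](CC)(CC)CC)CC[C@]1(C)O2 | intermediate
22 | (S)-citronellal, (3S)-3,7-dimethyloct-6-enal | O=CC[C@@H](C)CCC=C(C)C | starting material
23 | (3S)-3,7-dimethylocta-1,6-dien-1-yl nonafluorobutane-1-sulfonate, E/Z mixture (not isolated) | FC(F)(F)C(F)(F)C(F)(F)C(F)(F)S(=O)(=O)OC=C[C@@H](C)CCC=C(C)C | intermediate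
24 | (3S)-3,7-dimethyloct-6-en-1-yne | C#C[C@@H](C)CCC=C(C)C | intermediate
25 | dicyclohexyl[(1E,3S)-3,7-dimethylocta-1,6-dien-1-yl]borane (not isolated) | C1CCCCC1B(C1CCCCC1)/C=C/[C@@H](C)CCC=C(C)C | intermediate
26 | ethyl[(1E,3S)-3,7-dimethylocta-1,6-dien-1-yl]zinc (not isolated) | CC[Zn]/C=C/[C@@H](C)CCC=C(C)C | intermediate
27 | (3E,5R,6E,8S)-trienol on the (1S,2S,3S,4R)-oxabicycle (see step 17) | O[C@H](/C=C/[C@@H](C)CCC=C(C)C)/C(C)=C/CC[C@@]1(C)[C@H](CCCO[Si](C)(C)C(C)(C)C)[C@@]2(C(C)CO[Si](CC)(CC)CC)CC[C@]1(C)O2 | intermediate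
28 | acetate of 27 | CC(=O)O[C@H](/C=C/[C@@H](C)CCC=C(C)C)/C(C)=C/CC[C@@]1(C)[C@H](CCCO[Si](C)(C)C(C)(C)C)[C@@]2(C(C)CO[Si](CC)(CC)CC)CC[C@]1(C)O2 | intermediate
29 | oxa-bridged aldehyde from 28, CH(CH3)CHO on the bridgehead (not isolated) | CC(=O)O[C@H](/C=C/[C@@H](C)CCC=C(C)C)/C(C)=C/CC[C@@]1(C)[C@H](CCCO[Si](C)(C)C(C)(C)C)[C@@]2(C(C)C=O)CC[C@]1(C)O2 | intermediate
30 | tert-butyldimethylsilyl ether of the target at the hydroxypropyl oxygen | CC(=O)O[C@H](/C=C/[C@@H](C)CCC=C(C)C)/C(C)=C/CC[C@@]1(C)[C@H](CCCO[Si](C)(C)C(C)(C)C)/C(=C(/C)C=O)CC[C@]1(C)O | intermediate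
31 | (2Z)-2-[(2R,3S,4S)-3-[(3E,5R,6E,8S)-5-acetoxy-4,8,12-trimethyltrideca-3,6,11-trien-1-yl]-4-hydroxy-2-(3-hydroxypropyl)-3,4-dimethylcyclohexylidene]propanal | CC(=O)O[C@H](/C=C/[C@@H](C)CCC=C(C)C)/C(C)=C/CC[C@@]1(C)[C@H](CCCO)/C(=C(/C)C=O)CC[C@]1(C)O | target

Total step count: 20. Longest linear sequence: 17 steps (steps 1–5, 8–15, 17–20).

Steps most likely to fail

1. Step 11. The congested adduct, with two adjacent fully substituted carbons, may revert to the conjugated enal, the furan may instead undergo conjugate addition, or the catalyst may not control the enal face. The fallback sets out from ester 14 and comes back at 17. Me2AlCl (CH2Cl2, −78 °C) should promote cycloaddition of the ester itself to the racemic methyl ester cycloadduct F1. After a cold quench this is reduced with LiAlH4 to the racemic primary alcohol F2, whose cycloreversion would no longer regenerate a conjugated dienophile. Esterification with (S)-2-methoxy-2-phenylacetic acid (DCC, DMAP) and chromatographic separation of the two ring-diastereomeric sets should give the mandelate of the required ring enantiomer F3. Cleavage with i-Bu2AlH returns that alcohol as a single ring enantiomer, and Dess–Martin oxidation gives 17.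

2. Step 19. Oxidative cleavage of the β-branched silyl ether may be incomplete, and the elimination may give the wrong alkene geometry. The fallback sets out from 28 and comes back at 30. HF·pyridine/pyridine (THF, 0 °C) should remove the triethylsilyl group selectively to give the primary alcohol F4. Dess–Martin periodinane/NaHCO3 then gives aldehyde 29, now isolated, and the elimination is run as a separate operation (DBU, CH2Cl2). If the geometrical isomers do not converge, the mixture is equilibrated photochemically (350 nm) and the unwanted isomer is recycled.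

3. Step 17. Ligand control at the new carbinol centre of the α-branched enal may be insufficient. The fallback sets out from 21 and 24 and comes back at 27. Hydrozirconation of 24 (Cp2Zr(H)Cl), transmetalation with Me2Zn and ligand-free addition to 21 gives 27 together with its carbinol epimer F5. MnO2 oxidises both to the cross-conjugated dienone F6. (S)-2-Methyl-CBS-oxazaborolidine with catecholborane (−78 °C) should then reduce F6 to 27, the α-methyl-branched alkenyl group acting as the large substituent.

Further compounds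
F1 | step 11 | methyl (3aS,6R,7S,7aR)-7-{3-[(tert-butyldimethylsilyl)oxy]propyl}-6-{(2RS)-1-[(triethylsilyl)oxy]propan-2-yl}-1,6,7,7a-tetrahydro-3H-3a,6-epoxy-2-benzothiophene-7a-carboxylate, formed as the racemate (enantiomer drawn is the one carried on) | COC(=O)[C@@]1(CS2)[C@H](CCCO[Si](C)(C)C(C)(C)C)[C@@]3(C(C)CO[Si](CC)(CC)CC)C=C[C@]1(C2)O3
F2 | step 11 | primary alcohol from F1 (CH2OH in place of CO2CH3), racemic before and single ring enantiomer after resolution | OC[C@@]1(CS2)[C@H](CCCO[Si](C)(C)C(C)(C)C)[C@@]3(C(C)CO[Si](CC)(CC)CC)C=C[C@]1(C2)O3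
F3 | step 11 | (S)-2-methoxy-2-phenylacetate of F2 | CO[C@H](C(=O)OC[C@@]1(CS2)[C@H](CCCO[Si](C)(C)C(C)(C)C)[C@@]3(C(C)CO[Si](CC)(CC)CC)C=C[C@]1(C2)O3)c1ccccc1
F4 | step 19 | primary alcohol from 28 (CH2OH in place of CH2OSiEt3) | CC(=O)O[C@H](/C=C/[C@@H](C)CCC=C(C)C)/C(C)=C/CC[C@@]1(C)[C@H](CCCO[Si](C)(C)C(C)(C)C)[C@@]2(C(C)CO)CC[C@]1(C)O2
F5 | step 17 | (5S)-epimer of 27 | O[C@@H](/C=C/[C@@H](C)CCC=C(C)C)/C(C)=C/CC[C@@]1(C)[C@H](CCCO[Si](C)(C)C(C)(C)C)[C@@]2(C(C)CO[Si](CC)(CC)CC)CC[C@]1(C)O2
F6 | step 17 | (3E,6E,8S)-trideca-3,6,11-trien-5-one corresponding to 27 | O=C(/C=C/[C@@H](C)CCC=C(C)C)/C(C)=C/CC[C@@]1(C)[C@H](CCCO[Si](C)(C)C(C)(C)C)[C@@]2(C(C)CO[Si](CC)(CC)CC)CC[C@]1(C)O2
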